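**Retrosynthetic overview**
- Target ⇐ ketal hydrolysis ⇐ (3S)-isoflavan ketal ⇐ one-flask asymmetric transfer hydrogenation / dynamic kinetic resolution / quinone-methide reduction of a 7-hydroxyisoflavone (sets C-3).
- Isoflavone ⇐ flavanone by oxidative 2,3-aryl shift with PhI(OH)OTs, the laboratory counterpart of isoflavone synthase, run on the free phenol.
- Flavanone ⇐ 2'-hydroxychalcone (oxa-Michael closure of ring C, as chalcone isomerase does) ⇐ 2,4-dihydroxyacetophenone (ring A) + ring B aldehyde.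
- Ring B aldehyde ⇐ 2,3,4-trihydroxybenzaldehyde by 4-O-prenylation, aromatic Claisen rearrangement (gives the 1,1-dimethylallyl group), then catechol ketal and 2-O-methylation.
- Ring order: rings A and B are bought; ring C is the only ring made (step 4), then rearranged (step 5) and reduced (step 6).

Assumption: the stereocentre (C-3 of the isoflavan) is (S), as read from the SMILES.
Abbreviation: Ar = 4-methoxy-7-(2-methylbut-3-en-2-yl)-2,2-diphenyl-1,3-benzodioxol-5-yl (ring B with its catechol tied as the diphenylmethylene ketal).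

**Route**

Step 1
Reactants: 1 2,3,4-trihydroxybenzaldehyde; 2 prenyl bromide (1-bromo-3-methylbut-2-ene)
Product: 3 2,3-dihydroxy-4-[(3-methylbut-2-en-1-yl)oxy]benzaldehyde
Conditions: NaHCO3 (1.5 equiv), NaI (cat.), DMF, 40 °C
Reagents that add atoms: prenyl bromide, CC(C)=CCBr
Why: Williamson etherification; the 4-OH (para to the formyl group) is the most acidic phenol and the 2-OH is hydrogen-bonded to C=O, so a weak base ionises and alkylates O-4 only.

Step 2
Reactants: 3 2,3-dihydroxy-4-[(3-methylbut-2-en-1-yl)oxy]benzaldehyde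
Product: 5 2,3,4-trihydroxy-5-(2-methylbut-3-en-2-yl)benzaldehyde, via ortho-dienone 4 (not isolated)
Conditions: PhNEt2, 190 °C, argon, 2 h
Reagents that add atoms: none
Why: Aromatic Claisen rearrangement; the [3,3] shift delivers the allyl unit with allylic inversion to the only free ortho carbon (C-5, since C-3 carries OH) and dienone 4 enolises to the phenol, so the tertiary 1,1-dimethylallyl attachment arises directly.

Step 3
Reactants: 5 2,3,4-trihydroxy-5-(2-methylbut-3-en-2-yl)benzaldehyde; 6 dichlorodiphenylmethane; 7 iodomethane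
Product: 9 4-methoxy-7-(2-methylbut-3-en-2-yl)-2,2-diphenyl-1,3-benzodioxole-5-carbaldehyde (Ar-CHO), via hydroxy ketal 8 (not isolated)
Conditions: Ph2CCl2 (1.1 equiv), K2CO3 (4 equiv), MeCN, 60 °C; then MeI (2 equiv), 50 °C
Reagents that add atoms: dichlorodiphenylmethane, ClC(Cl)(c1ccccc1)c1ccccc1; iodomethane, CI
Why: Catechol ketalisation with a gem-dichloride followed by O-methylation (SN2) in one pot; the 3,4-diol closes the five-membered ketal because the 2-OH is chelated to the aldehyde, and that remaining phenol is then methylated.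

Step 4
Reactants: 9 Ar-CHO; 10 2,4-dihydroxyacetophenone
Product: 12 rac-7-hydroxy-2-Ar-chroman-4-one (flavanone), via chalcone 11 (not isolated)
Conditions: KOH (50% aq), EtOH, rt, 48 h; then AcOH to pH 6, reflux, 24 h
Reagents that add atoms: 2,4-dihydroxyacetophenone, CC(=O)c1ccc(O)cc1O
Why: Claisen–Schmidt aldol condensation gives the (E)-2'-hydroxychalcone and the acetate-buffered reflux closes ring C by reversible 6-endo oxa-Michael addition; the C-2 stereocentre is racemic and is erased in step 5.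

Step 5
Reactants: 12 rac-7-hydroxy-2-Ar-chroman-4-one
Product: 14 7-hydroxy-3-Ar-4H-chromen-4-one (isoflavone), via 2-methoxyisoflavanone 13 (not isolated)
Conditions: PhI(OH)OTs (1.2 equiv), MeOH/CH2Cl2 (3:1), rt, 12 h; then 45 °C, 1 h
Reagents that add atoms: none
Why: Hypervalent-iodine oxidative 2,3-aryl migration of a flavanone; the enol attacks trivalent iodine at C-3, the very electron-rich ring B shifts from C-2 to C-3 as iodobenzene leaves, and methanol caps the C-2 oxocarbenium ion and is then eliminated, while the acyl-deactivated 7-phenol and the hindered monosubstituted vinyl group are far less nucleophilic than the enol, so no protection is used.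

Step 6
Reactants: 14 7-hydroxy-3-Ar-4H-chromen-4-one
Product: 18 (3S)-3-Ar-chroman-7-ol, via isoflavanone 15 (not isolated), via cis-isoflavan-4-ol 16 (not isolated), via quinone methide 17 (not isolated)
Conditions: RuCl(p-cymene)[(S,S)-TsDPEN] (5 mol %), HCO2H/Et3N (5:2), DMF, 40 °C then 60 °C, argon
Reagents that add atoms: none
Why: Proposed new method: Noyori–Ikariya asymmetric transfer hydrogenation run through to the isoflavan in one flask; Ru–H conjugate reduction gives isoflavanone 15, whose C-3 epimerises quickly under Et3N, the (S,S) catalyst reduces its (3S) form anti to the aryl group (dynamic kinetic resolution) to cis-(3S,4S)-16, this 2,4-dioxygenated benzylic alcohol loses water through the free 7-OH to para-quinone methide 17, and 1,6-hydride addition at C-4 gives 18 with C-3 untouched and the isolated vinyl group unreduced; the closest known reaction types are transfer hydrogenation of isoflavones to cis-isoflavan-4-ols with dynamic kinetic resolution and hydride reduction of para-quinone methides.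

Step 7
Reactants: 18 (3S)-3-Ar-chroman-7-ol
Product: 19 4-[(3S)-7-hydroxychroman-3-yl]-3-methoxy-6-(2-methylbut-3-en-2-yl)benzene-1,2-diol (target)
Conditions: AcOH/H2O (4:1), 90 °C, argon, 3 h
Reagents that add atoms: none
Why: Acid-catalysed ketal hydrolysis through the stabilised diphenyl oxocarbenium ion; the weak acid does not protonate the monosubstituted alkene, and the methyl ether and the non-epimerisable C-3 stereocentre are untouched.

**Compound list**
1 | 2,3,4-trihydroxybenzaldehyde | O=Cc1ccc(O)c(O)c1O | starting material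
2 | prenyl bromide (1-bromo-3-methylbut-2-ene) | CC(C)=CCBr | starting material
3 | 2,3-dihydroxy-4-[(3-methylbut-2-en-1-yl)oxy]benzaldehyde | O=Cc1ccc(OCC=C(C)C)c(O)c1O | intermediate
4 | 5,6-dihydroxy-3-(2-methylbut-3-en-2-yl)-4-oxocyclohexa-1,5-diene-1-carbaldehyde (racemic ortho-dienone) | O=CC1=CC(C(C)(C)C=C)C(=O)C(O)=C1O | intermediate (not isolated)
5 | 2,3,4-trihydroxy-5-(2-methylbut-3-en-2-yl)benzaldehyde | O=Cc1cc(C(C)(C)C=C)c(O)c(O)c1O | intermediate
6 | dichlorodiphenylmethane | ClC(Cl)(c1ccccc1)c1ccccc1 | starting material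
7 | iodomethane | CI | starting material
8 | 4-hydroxy-7-(2-methylbut-3-en-2-yl)-2,2-diphenyl-1,3-benzodioxole-5-carbaldehyde | O=Cc1cc(C(C)(C)C=C)c2OC(c3ccccc3)(c3ccccc3)Oc2c1O | intermediate (not isolated)
9 | 4-methoxy-7-(2-methylbut-3-en-2-yl)-2,2-diphenyl-1,3-benzodioxole-5-carbaldehyde | O=Cc1cc(C(C)(C)C=C)c2OC(c3ccccc3)(c3ccccc3)Oc2c1OC | intermediate
10 | 2,4-dihydroxyacetophenone | CC(=O)c1ccc(O)cc1O | starting material
11 | (E)-1-(2,4-dihydroxyphenyl)-3-[4-methoxy-7-(2-methylbut-3-en-2-yl)-2,2-diphenyl-1,3-benzodioxol-5-yl]prop-2-en-1-one | O=C(/C=C/c1cc(C(C)(C)C=C)c2OC(c3ccccc3)(c3ccccc3)Oc2c1OC)c1ccc(O)cc1O | intermediate (not isolated)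
12 | rac-7-hydroxy-2-[4-methoxy-7-(2-methylbut-3-en-2-yl)-2,2-diphenyl-1,3-benzodioxol-5-yl]chroman-4-one | O=C1CC(c2cc(C(C)(C)C=C)c3OC(c4ccccc4)(c4ccccc4)Oc3c2OC)Oc2cc(O)ccc21 | intermediate
13 | 7-hydroxy-2-methoxy-3-[4-methoxy-7-(2-methylbut-3-en-2-yl)-2,2-diphenyl-1,3-benzodioxol-5-yl]chroman-4-one (racemic, diastereomer mixture) | COC1Oc2cc(O)ccc2C(=O)C1c1cc(C(C)(C)C=C)c2OC(c3ccccc3)(c3ccccc3)Oc2c1OC | intermediate (not isolated)
14 | 7-hydroxy-3-[4-methoxy-7-(2-methylbut-3-en-2-yl)-2,2-diphenyl-1,3-benzodioxol-5-yl]-4H-chromen-4-one | O=c1c(-c2cc(C(C)(C)C=C)c3OC(c4ccccc4)(c4ccccc4)Oc3c2OC)coc2cc(O)ccc12 | intermediate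
15 | 7-hydroxy-3-[4-methoxy-7-(2-methylbut-3-en-2-yl)-2,2-diphenyl-1,3-benzodioxol-5-yl]chroman-4-one (C-3 epimerising; reduced as its (3S) form) | O=C1c2ccc(O)cc2OCC1c1cc(C(C)(C)C=C)c2OC(c3ccccc3)(c3ccccc3)Oc2c1OC | intermediate (not isolated)
16 | (3S,4S)-3-[4-methoxy-7-(2-methylbut-3-en-2-yl)-2,2-diphenyl-1,3-benzodioxol-5-yl]chromane-4,7-diol (cis) | C=CC(C)(C)c1cc([C@H]2COc3cc(O)ccc3[C@H]2O)c(OC)c2OC(c3ccccc3)(c3ccccc3)Oc12 | intermediate (not isolated)
17 | (3S)-3-[4-methoxy-7-(2-methylbut-3-en-2-yl)-2,2-diphenyl-1,3-benzodioxol-5-yl]-2,3-dihydro-7H-chromen-7-one (para-quinone methide) | C=CC(C)(C)c1cc([C@H]2COC3=CC(=O)C=CC3=C2)c(OC)c2OC(c3ccccc3)(c3ccccc3)Oc12 | intermediate (not isolated)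
18 | (3S)-3-[4-methoxy-7-(2-methylbut-3-en-2-yl)-2,2-diphenyl-1,3-benzodioxol-5-yl]chroman-7-ol | C=CC(C)(C)c1cc([C@H]2COc3cc(O)ccc3C2)c(OC)c2OC(c3ccccc3)(c3ccccc3)Oc12 | intermediate
19 | 4-[(3S)-7-hydroxychroman-3-yl]-3-methoxy-6-(2-methylbut-3-en-2-yl)benzene-1,2-diol | C=CC(C)(C)c1cc([C@H]2COc3cc(O)ccc3C2)c(OC)c(O)c1O | target

**Count**
Total steps: 7. Longest linear sequence: 7 steps (1 → 3 → 5 → 9 → 12 → 14 → 18 → 19); 10 enters at step 4.

**Steps most likely to fail, with fallbacks**

Step 2 is the first risk: a free trihydroxybenzaldehyde at 190 °C may lose the prenyl group, give the abnormal Claisen product or cyclise to a dihydrobenzofuran. The fallback sets out from 1 and comes back at 9, replacing the sigmatropic shift by a cross-coupling. Br2 in AcOH brominates 1 at C-5 (ortho to the 4-OH, para to the 2-OH) to give 5-bromo-2,3,4-trihydroxybenzaldehyde F1. Ph2CCl2/K2CO3 then gives 7-bromo-4-hydroxy-2,2-diphenyl-1,3-benzodioxole-5-carbaldehyde F2, and MeI gives 7-bromo-4-methoxy-2,2-diphenyl-1,3-benzodioxole-5-carbaldehyde F3. HC(OMe)3 with catalytic TsOH in MeOH masks the aldehyde, which the allylboronate would otherwise attack, as 7-bromo-5-(dimethoxymethyl)-4-methoxy-2,2-diphenyl-1,3-benzodioxole F4. A branch-selective (γ) Suzuki–Miyaura coupling with 3-methylbut-2-enylboronic acid pinacol ester [Pd(OAc)2, a bulky dialkylbiarylphosphine chosen for branched selectivity, K3PO4, THF/H2O, 40 °C] gives 5-(dimethoxymethyl)-4-methoxy-7-(2-methylbut-3-en-2-yl)-2,2-diphenyl-1,3-benzodioxole F5. 1 M HCl in THF at rt releases 9.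

Step 5 is the second risk: flavone formation by dehydrogenation, ring contraction by migration of ring A, or attack of the oxidant on the vinyl group. The fallback sets out from 11 (step 4 stopped before the buffered reflux and the chalcone isolated) and comes back at 14. PhI(OAc)2 with TsOH·H2O in MeOH/HC(OMe)3 at rt effects the 1,2-aryl shift on the open chain to give rac-1-(2,4-dihydroxyphenyl)-3,3-dimethoxy-2-[4-methoxy-7-(2-methylbut-3-en-2-yl)-2,2-diphenyl-1,3-benzodioxol-5-yl]propan-1-one F6. Catalytic HCl in MeOH at 50 °C then closes ring C by attack of the 2'-OH on the acetal carbon and loss of methanol, giving 14. Ring C is thus formed after the aryl shift instead of before it, which removes the flavone and ring-contraction pathways.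

Step 6 is the third risk: the ruthenium hydride may stop at the alcohol, or the quinone methide may tautomerise to the isoflav-3-ene and erode the ee. The fallback sets out from 14 and comes back at 18. The transfer hydrogenation is run at 25–30 °C so that it stops at 16, which is isolated. 16 is then deoxygenated by ionic hydrogenation (Et3SiH, 10 equiv, BF3·OEt2, CH2Cl2, −78 °C), where excess silane captures the C-4 cation before it can lose H-3. The ee of 18 is checked by chiral HPLC. This fallback makes no new compound (entry F0).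

**Further compounds**
F1 | step 2 | 5-bromo-2,3,4-trihydroxybenzaldehyde | O=Cc1cc(Br)c(O)c(O)c1O
F2 | step 2 | 7-bromo-4-hydroxy-2,2-diphenyl-1,3-benzodioxole-5-carbaldehyde | O=Cc1cc(Br)c2OC(c3ccccc3)(c3ccccc3)Oc2c1O
F3 | step 2 | 7-bromo-4-methoxy-2,2-diphenyl-1,3-benzodioxole-5-carbaldehyde | O=Cc1cc(Br)c2OC(c3ccccc3)(c3ccccc3)Oc2c1OC
F4 | step 2 | 7-bromo-5-(dimethoxymethyl)-4-methoxy-2,2-diphenyl-1,3-benzodioxole | COC(OC)c1cc(Br)c2OC(c3ccccc3)(c3ccccc3)Oc2c1OC
F5 | step 2 | 5-(dimethoxymethyl)-4-methoxy-7-(2-methylbut-3-en-2-yl)-2,2-diphenyl-1,3-benzodioxole | COC(OC)c1cc(C(C)(C)C=C)c2OC(c3ccccc3)(c3ccccc3)Oc2c1OC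
F6 | step 5 | rac-1-(2,4-dihydroxyphenyl)-3,3-dimethoxy-2-[4-methoxy-7-(2-methylbut-3-en-2-yl)-2,2-diphenyl-1,3-benzodioxol-5-yl]propan-1-one | COC(OC)C(C(=O)c1ccc(O)cc1O)c1cc(C(C)(C)C=C)c2OC(c3ccccc3)(c3ccccc3)Oc2c1OC
F0 | step 6 | none | none
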